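The route rests on cutting the bond between the benzoyloxymethyl carbon and the quaternary carbinol carbon C1 of the cyclohexene ring. The key step exploits two features of that ring: C1–OH and the C2 benzoyloxy oxygen are cis, so they can be tied into a cis-fused dioxolane, and the chlorine-bearing C6 can stand as a ketone, which makes C1 an enolisable α-carbon. In one flask the lithium enolate of an enantiopure cis-fused acetonide enone (from a catalytic desymmetrisation of a meso endoperoxide) adds to formaldehyde and is benzoylated: three components, the C–C bond and the quaternary stereocentre, set by the ring fusion. Reduction, epoxide closure and HCl opening finish.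

Key step: step 4

Atom labels: C1 = ring carbon bearing OH and CH2OBz, C2 = CH–OBz, C3 = CH–OH, C4=C5 = alkene, C6 = CH–Cl; the same labels are used for the corresponding carbons of all intermediates in the Why lines.
Remark: cis-cyclohexa-3,5-diene-1,2-diol (benzene cis-dihydrodiol from microbial oxidation of benzene) is taken as a purchasable starting material.
Remark: the sense of induction of the cinchona base in step 3 is assumed; if the antipode forms, the pseudoenantiomeric catalyst (9-O-acetylcupreidine) is used instead.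

Step 1
Reactants: 1 (1R,2S)-cyclohexa-3,5-diene-1,2-diol (cis, meso)
Product: 2 (3aR,7aS)-2,2-dimethyl-3a,7a-dihydro-1,3-benzodioxole (meso cis-fused acetonide)
Conditions: Me2C(OMe)2, TsOH (cat.), CH2Cl2, 0 °C
Reagents that add atoms: 2,2-dimethoxypropane, COC(C)(C)OC
Why: Acid-catalysed transacetalisation of the cis-1,2-diol should give the cis-fused acetonide without touching a stereocentre, run cold and briefly so that dehydration to phenol does not compete.

Step 2
Reactants: 2 (3aR,7aS)-2,2-dimethyl-3a,7a-dihydro-1,3-benzodioxole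
Product: 3 meso endoperoxide (2,3-dioxabicyclo[2.2.2]oct-5-ene with a cis-7,8-isopropylidenedioxy group anti to the O–O bridge)
Conditions: O2, TPP (cat.), hν, CH2Cl2, −30 °C
Reagents that add atoms: oxygen, O=O
Why: The [4+2] cycloaddition of singlet oxygen to the diene should occur on the face anti to the dioxolane, so both new C–O bonds (C3 and C6) are trans to the neighbouring acetal oxygens.

Step 3
Reactants: 3 meso endoperoxide
Product: 5 (4S,5R,6R)-4-acetoxy-5,6-(isopropylidenedioxy)cyclohex-2-en-1-one, via hydroxy enone 4 (not isolated)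
Conditions: 9-O-acetylcupreine (10 mol %), CH2Cl2, rt; then Ac2O, pyridine, DMAP (cat.), 0 °C
Reagents that add atoms: acetic anhydride, CC(=O)OC(C)=O
Why: In a chiral-base-catalysed Kornblum–DeLaMare rearrangement the catalyst should remove one of the two enantiotopic bridgehead protons, so that O–O cleavage gives the γ-hydroxy enone with the absolute configuration of C1, C2 and C3 fixed by the catalyst (desymmetrisation of a meso compound), and the sensitive alcohol is esterified in the same flask.

Step 4
Reactants: 5 (4S,5R,6R)-4-acetoxy-5,6-(isopropylidenedioxy)cyclohex-2-en-1-one; 6 formaldehyde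
Product: 9 [(1R,5S,6R)-5-acetoxy-1,6-(isopropylidenedioxy)-2-oxocyclohex-3-en-1-yl]methyl benzoate, via lithium dienolate 7 (not isolated), via lithium aldolate 8 (not isolated)
Conditions: LiHMDS (1.1 equiv), THF, −78 °C; CH2O (gas, from cracked paraformaldehyde), −78 °C; BzCl, −78 → 0 °C
Reagents that add atoms: benzoyl chloride, O=C(Cl)c1ccccc1
Why: LiHMDS should remove the α′-proton at C1 (the acetal-bearing carbon next to the C6 ketone) of enone 5 to give the cross-conjugated lithium dienolate 7, which adds to monomeric formaldehyde to give alkoxide 8, and benzoyl chloride then acylates this alkoxide, so that ring, CH2 unit and benzoyl group are joined in one flask. The closest known reaction type is the aldol reaction of a ketone or aldehyde enolate with formaldehyde at an α-carbon that carries an acetal oxygen (the branching of isopropylidene-protected sugars, and Seebach-type alkylations of dioxolane enolates). No ring is closed. The one new stereocentre, the quaternary C1, is controlled by the ring fusion: the electrophile can only enter on the face that keeps the 1,3-dioxolane cis-fused to the six-membered ring, so the C1–O bond is regenerated with retention and the new CH2O group ends trans to the C2 oxygen. The step needs α′- over γ-deprotonation, secured by the kinetic amide base at −78 °C, and an enolate that does not expel the C2 oxygen, secured by the five-membered ring, which holds that C–O bond close to the nodal plane of the enolate π system. Acylation in situ blocks retro-aldol cleavage of the β-hydroxy ketone.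

Step 5
Reactants: 9 [(1R,5S,6R)-5-acetoxy-1,6-(isopropylidenedioxy)-2-oxocyclohex-3-en-1-yl]methyl benzoate
Product: 10 [(1R,5S,6R)-5-acetoxy-1,6-dihydroxy-2-oxocyclohex-3-en-1-yl]methyl benzoate
Conditions: TFA/H2O (9:1), 0 °C → rt
Reagents that add atoms: none
Why: Acid-catalysed acetal hydrolysis should free the cis-diol while the esters and the enone survive, and no stereocentre is touched because C1 is quaternary.

Step 6
Reactants: 10 [(1R,5S,6R)-5-acetoxy-1,6-dihydroxy-2-oxocyclohex-3-en-1-yl]methyl benzoate
Product: 11 [(1R,5S,6R)-5-acetoxy-6-(benzoyloxy)-1-hydroxy-2-oxocyclohex-3-en-1-yl]methyl benzoate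
Conditions: BzCl (1.1 equiv), pyridine, CH2Cl2, −20 → 0 °C
Reagents that add atoms: benzoyl chloride, O=C(Cl)c1ccccc1
Why: Acylation with benzoyl chloride/pyridine should discriminate the secondary C2 hydroxyl from the hindered tertiary C1 hydroxyl, and the low temperature suppresses acetyl migration from O3.

Step 7
Reactants: 11 [(1R,5S,6R)-5-acetoxy-6-(benzoyloxy)-1-hydroxy-2-oxocyclohex-3-en-1-yl]methyl benzoate
Product: 12 [(1S,2R,5S,6R)-5-acetoxy-6-(benzoyloxy)-1,2-dihydroxycyclohex-3-en-1-yl]methyl benzoate
Conditions: Me4NBH(OAc)3, MeCN/AcOH (1:1), −30 °C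
Reagents that add atoms: none
Why: In a hydroxyl-directed (Saksena–Evans) 1,2-reduction the tertiary C1 hydroxyl should bind the triacetoxyborohydride and deliver hydride to the same face of the C6 carbonyl, so the new C6 hydroxyl is trans to the C1 hydroxyl.

Step 8
Reactants: 12 [(1S,2R,5S,6R)-5-acetoxy-6-(benzoyloxy)-1,2-dihydroxycyclohex-3-en-1-yl]methyl benzoate
Product: 13 [(1S,2R,3S,6S)-3-acetoxy-2-(benzoyloxy)-7-oxabicyclo[4.1.0]hept-4-en-1-yl]methyl benzoate
Conditions: PPh3, DIAD, THF, 0 °C → rt
Reagents that add atoms: none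
Why: In a Mitsunobu cyclodehydration of the trans-1,2-diol the secondary allylic C6 hydroxyl should be activated as the oxyphosphonium ion and displaced from the rear by the trans-diaxial tertiary C1 oxygen, giving the epoxide cis to the C2 benzoate with inversion at C6.

Step 9
Reactants: 13 [(1S,2R,3S,6S)-3-acetoxy-2-(benzoyloxy)-7-oxabicyclo[4.1.0]hept-4-en-1-yl]methyl benzoate
Product: 15 [(1R,2R,5S,6R)-6-(benzoyloxy)-2-chloro-1,5-dihydroxycyclohex-3-en-1-yl]methyl benzoate (target CNP0326102.1), via chlorohydrin acetate 14 (not isolated)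
Conditions: HCl (2 M in Et2O), CH2Cl2, −20 °C; then MeOH, rt
Reagents that add atoms: hydrogen chloride, Cl
Why: Acid-mediated trans-diaxial (Fürst–Plattner) opening of the vinyl epoxide by chloride at the allylic C6 with inversion should give the trans chlorohydrin (the quaternary C1 between two acyloxy-bearing carbons is not attacked), and the same HCl then catalyses transesterification of the acetate with methanol, which is much faster than that of the benzoates.

Compound list
1 | (1R,2S)-cyclohexa-3,5-diene-1,2-diol (cis, meso) | O[C@H]1C=CC=C[C@H]1O | starting material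
2 | (3aR,7aS)-2,2-dimethyl-3a,7a-dihydro-1,3-benzodioxole (meso cis-fused acetonide) | CC1(C)O[C@H]2C=CC=C[C@H]2O1 | intermediate
3 | meso endoperoxide, 2,3-dioxabicyclo[2.2.2]oct-5-ene with cis-7,8-isopropylidenedioxy group anti to the O–O bridge | CC1(C)O[C@H]2[C@H]3C=C[C@H](OO3)[C@H]2O1 | intermediate
4 | (4S,5R,6R)-4-hydroxy-5,6-(isopropylidenedioxy)cyclohex-2-en-1-one (not isolated) | CC1(C)O[C@H]2C(=O)C=C[C@H](O)[C@H]2O1 | intermediate
5 | (4S,5R,6R)-4-acetoxy-5,6-(isopropylidenedioxy)cyclohex-2-en-1-one | CC1(C)O[C@H]2C(=O)C=C[C@H](OC(C)=O)[C@H]2O1 | intermediate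
6 | formaldehyde | C=O | starting material
7 | lithium dienolate of 5 (O–C6=C1; not isolated) | CC1(C)OC2=C([O-])C=C[C@H](OC(C)=O)[C@H]2O1.[Li+] | intermediate
8 | lithium alkoxide of the C1-hydroxymethyl aldol adduct (not isolated) | CC1(C)O[C@@]2(C[O-])C(=O)C=C[C@H](OC(C)=O)[C@H]2O1.[Li+] | intermediate
9 | [(1R,5S,6R)-5-acetoxy-1,6-(isopropylidenedioxy)-2-oxocyclohex-3-en-1-yl]methyl benzoate | CC1(C)O[C@@]2(COC(=O)c3ccccc3)C(=O)C=C[C@H](OC(C)=O)[C@H]2O1 | intermediate
10 | [(1R,5S,6R)-5-acetoxy-1,6-dihydroxy-2-oxocyclohex-3-en-1-yl]methyl benzoate | O=C(OC[C@]1(O)C(=O)C=C[C@H](OC(C)=O)[C@H]1O)c1ccccc1 | intermediate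
11 | [(1R,5S,6R)-5-acetoxy-6-(benzoyloxy)-1-hydroxy-2-oxocyclohex-3-en-1-yl]methyl benzoate | O=C(OC[C@]1(O)C(=O)C=C[C@H](OC(C)=O)[C@H]1OC(=O)c1ccccc1)c1ccccc1 | intermediate
12 | [(1S,2R,5S,6R)-5-acetoxy-6-(benzoyloxy)-1,2-dihydroxycyclohex-3-en-1-yl]methyl benzoate | O=C(OC[C@]1(O)[C@H](O)C=C[C@H](OC(C)=O)[C@H]1OC(=O)c1ccccc1)c1ccccc1 | intermediate
13 | [(1S,2R,3S,6S)-3-acetoxy-2-(benzoyloxy)-7-oxabicyclo[4.1.0]hept-4-en-1-yl]methyl benzoate | O=C(OC[C@]1(O2)[C@@H]2C=C[C@H](OC(C)=O)[C@H]1OC(=O)c1ccccc1)c1ccccc1 | intermediate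
14 | [(1R,2R,5S,6R)-5-acetoxy-6-(benzoyloxy)-2-chloro-1-hydroxycyclohex-3-en-1-yl]methyl benzoate (not isolated) | O=C(OC[C@]1(O)[C@H](Cl)C=C[C@H](OC(C)=O)[C@H]1OC(=O)c1ccccc1)c1ccccc1 | intermediate
15 | [(1R,2R,5S,6R)-6-(benzoyloxy)-2-chloro-1,5-dihydroxycyclohex-3-en-1-yl]methyl benzoate (CNP0326102.1) | O=C(OC[C@]1(O)[C@H](Cl)C=C[C@H](O)[C@H]1OC(=O)c1ccccc1)c1ccccc1 | target

Total step count: 9
Longest linear sequence: 9 steps (1 → 15)

Steps most likely to fail

Step 4. The enolate may be lost before the C–C bond forms, either by expulsion of the C2 acetal oxygen followed by aromatisation or by competing γ-deprotonation at C3. Fallback: setting out from 5, soft enolisation (TBSOTf, Et3N, CH2Cl2, −78 °C) would give the 2-silyloxy diene, silyl dienol ether F1. A Lewis-acid-catalysed Mukaiyama hydroxymethylation with aqueous formaldehyde (Sc(OTf)3, THF/H2O) would then give the hydroxymethyl ketone F2, again with the cis ring fusion directing the new bond. Benzoylation of the primary alcohol (BzCl, pyridine) would bring the sequence back to 9.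

Step 3. The two enantiotopic bridgehead C–H bonds may be discriminated poorly on this acetonide-bearing endoperoxide, or the hydroxy enone may suffer base-induced elimination. Fallback: setting out from 3, reduction of the O–O bond with thiourea (MeOH) would give the meso diol F3 and acetylation (Ac2O, pyridine) the meso diacetate F4. Hydrolysis with Burkholderia cepacia lipase (phosphate buffer, pH 7) should cleave the acetate of the (R)-configured carbinol, as the Kazlauskas rule predicts, to give the monoacetate F5. Oxidation of the freed allylic alcohol (MnO2, CH2Cl2) would bring the sequence back to 5.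

Step 7. Ligand exchange at the hindered tertiary hydroxyl may be slow, so that hydride arrives from the other face and gives the cis-diol, which cannot close to the epoxide. Fallback: setting out from 11, a Luche reduction (NaBH4, CeCl3·7H2O, MeOH, −78 °C), in which external hydride should attack anti to the axial C1 hydroxyl, would give the cis-diol F6. SOCl2/Et3N would convert it into the cyclic sulfite F7. Opening with LiCl (DMF, 60 °C) at the allylic C6 with a single inversion, followed by aqueous work-up, would bring the sequence back to 14, which is deacetylated with HCl/MeOH as in step 9.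

Further compounds
F1 | step 4 | tert-butyldimethylsilyl dienol ether of 5 (2-silyloxy-1,3-diene, C6=C1) | CC1(C)OC2=C(O[Si](C)(C)C(C)(C)C)C=C[C@H](OC(C)=O)[C@H]2O1
F2 | step 4 | (4S,5R,6R)-4-acetoxy-6-(hydroxymethyl)-5,6-(isopropylidenedioxy)cyclohex-2-en-1-one | CC1(C)O[C@@]2(CO)C(=O)C=C[C@H](OC(C)=O)[C@H]2O1
F3 | step 3 | meso (3aR,4S,7R,7aS)-2,2-dimethyl-3a,4,7,7a-tetrahydro-1,3-benzodioxole-4,7-diol | CC1(C)O[C@H]2[C@H](O)C=C[C@H](O)[C@H]2O1
F4 | step 3 | meso diacetate of F3 | CC1(C)O[C@H]2[C@H](OC(C)=O)C=C[C@H](OC(C)=O)[C@H]2O1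
F5 | step 3 | (3aR,4S,7R,7aS)-7-hydroxy-2,2-dimethyl-3a,4,7,7a-tetrahydro-1,3-benzodioxol-4-yl acetate | CC1(C)O[C@H]2[C@H](O)C=C[C@H](OC(C)=O)[C@H]2O1
F6 | step 7 | [(1S,2S,5S,6R)-5-acetoxy-6-(benzoyloxy)-1,2-dihydroxycyclohex-3-en-1-yl]methyl benzoate (cis-diol) | O=C(OC[C@]1(O)[C@@H](O)C=C[C@H](OC(C)=O)[C@H]1OC(=O)c1ccccc1)c1ccccc1
F7 | step 7 | cyclic sulfite of F6 (O1,O6-sulfinyl, mixture at sulfur) | O=C(OC[C@]1(OS(=O)O2)[C@@H]2C=C[C@H](OC(C)=O)[C@H]1OC(=O)c1ccccc1)c1ccccc1
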